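**Plan**
- **Cuts:** After the phenols and the acid are unmasked, ring C is cut at O1–C2, C3–C4 and C4–C4a, giving 4-ethynylanisole, one formyl carbon and a free C8a phenol. Ring A is then cut at C8–C8a, C6–C7 and C4a–C8a.
- **Enabling feature:** Ring A carries oxygen on C5, C7 and C8a in a 1,3,5 pattern, and C8, which holds the stereocentre, lies between C7–O and C8a–O. An ynol ether (C7, C8) inserted into a 3-alkoxycyclobutenone (C8a, C6, C5, C4a) gives exactly this pattern, with the three oxygens differentiated as OH, OSi and OEt.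
- **Forward order:** side-chain stereocentre, siloxyalkyne, ring A by benzannulation, C4 by ortho-formylation at C4a, C3/C2/ring B by acetylide addition, ring C by 6-endo closure of the ynone, deprotection.
- **Stereochemistry:** The single stereocentre comes from a rhodium-catalysed enantioselective conjugate alkynylation of benzylidene Meldrum's acid. No later step breaks a bond at it.

Key step: step 6

Assumption: the (S)-antipode of the bisphosphine in step 2 is taken to give the (R)-adduct. The sense of induction is to be confirmed by optical rotation at the alkynoic acid of step 3, and the mirror-image ligand is used if the opposite holds.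

Step 1
Reactants: 1 benzaldehyde; 2 Meldrum's acid
Product: 3 5-benzylidene-2,2-dimethyl-1,3-dioxane-4,6-dione
Conditions: pyrrolidine (10 mol %), AcOH (10 mol %), toluene, rt
Reagents that add atoms: none
Why: Knoevenagel condensation of a non-enolisable aldehyde with the very acidic Meldrum's acid runs under mild amine–acid catalysis and gives a symmetric acceptor, so no alkene geometry has to be controlled.

Step 2
Reactants: 3 5-benzylidene-2,2-dimethyl-1,3-dioxane-4,6-dione; 4 ethynyltrimethylsilane
Product: 5 2,2-dimethyl-5-[(1R)-1-phenyl-3-(trimethylsilyl)prop-2-yn-1-yl]-1,3-dioxane-4,6-dione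
Conditions: [Rh(OAc)(C2H4)2]2 (2.5 mol %), (S)-(6,6'-dimethoxybiphenyl-2,2'-diyl)bis[bis(3,5-dimethylphenyl)phosphane] (5.5 mol %), 4 (excess), dioxane, rt
Reagents that add atoms: none
Why: Rhodium-catalysed enantioselective conjugate alkynylation, known for exactly this acceptor class: an alkynylrhodium species formed by acetate-assisted C–H metalation adds 1,4 to the doubly activated alkene, and the C2-symmetric biaryl bisphosphine blocks one alkene face and so sets the stereocentre as (R).

Step 3
Reactants: 5 2,2-dimethyl-5-[(1R)-1-phenyl-3-(trimethylsilyl)prop-2-yn-1-yl]-1,3-dioxane-4,6-dione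
Product: 7 (S)-3-phenylpent-4-ynoic acid, via silylalkynoic acid 6 (not isolated)
Conditions: DMF–H2O (10:1), 100 °C; then K2CO3, MeOH, rt; 1 M HCl
Reagents that add atoms: water, O
Why: Hydrolysis–decarboxylation of a 5-substituted Meldrum's acid is followed by carbonate-mediated protodesilylation on the carboxylate salt, which keeps the benzylic–propargylic C–H safe; the spatial arrangement is unchanged and the descriptor turns from R to S only because ethynyl ranks below phenyl.

Step 4
Reactants: 7 (S)-3-phenylpent-4-ynoic acid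
Product: 8 tert-butyl (S)-3-phenylpent-4-ynoate
Conditions: Cl3CC(=NH)Ot-Bu (2 equiv), CH2Cl2–cyclohexane, rt
Reagents that add atoms: tert-butyl 2,2,2-trichloroacetimidate, CC(C)(C)OC(=N)C(Cl)(Cl)Cl
Why: Trichloroacetimidate tert-butylation of a carboxylic acid (proton transfer, then tert-butyl transfer) needs neither base nor strong acid, so the terminal alkyne and the stereocentre are not disturbed.

Step 5
Reactants: 8 tert-butyl (S)-3-phenylpent-4-ynoate
Product: 11 tert-butyl (R)-3-phenyl-5-(triisopropylsilyloxy)pent-4-ynoate, via lithium acetylide 9 (not isolated), via lithium ynolate 10 (not isolated)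
Conditions: n-BuLi (1.0 equiv), THF, −78 °C; t-BuOOLi (from t-BuOOH and LiN(SiMe3)2, THF, −78 °C), −78 → −10 °C; i-Pr3SiOTf, −78 → 0 °C; Et3N-deactivated silica
Reagents that add atoms: tert-butyl hydroperoxide, CC(C)(C)OO; triisopropylsilyl trifluoromethanesulfonate, CC(C)[Si](C(C)C)(C(C)C)OS(=O)(=O)C(F)(F)F
Why: Acetylide oxidation with lithium tert-butyl peroxide (the carbanion attacks peroxide oxygen and expels tert-butoxide) gives the ynolate, which the bulky silyl triflate traps on oxygen; one equivalent of n-BuLi at −78 °C removes the C(sp)–H faster than it enolises or attacks the hindered ester, and the descriptor returns to R because the oxygenated alkynyl group outranks phenyl.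

Step 6
Reactants: 11 tert-butyl (R)-3-phenyl-5-(triisopropylsilyloxy)pent-4-ynoate; 12 3-ethoxycyclobut-2-en-1-one
Product: 17 tert-butyl (R)-3-[4-ethoxy-2-hydroxy-6-(triisopropylsilyloxy)phenyl]-3-phenylpropanoate, via vinylketene 13 (not isolated), via vinylcyclobutenone 14 (not isolated), via dienylketene 15 (not isolated), via cyclohexadienone 16 (not isolated)
Conditions: 12 (1.5 equiv), toluene (0.5 M), base-washed sealed tube, 110 → 130 °C
Reagents that add atoms: none
Why: Heating opens 12 by a conrotatory 4π electrocyclic reaction to vinylketene 13, whose carbonyl carbon (future C8a) is attacked by the carbon-substituted, nucleophilic terminus of ynol ether 11 (future C8) while the ketene α-carbon (future C6) bonds to the oxygen-bearing alkyne carbon (future C7), giving 14 by a regiospecific [2+2] cycloaddition. A second 4π opening breaks the bond between future C8a and C6 in 14 to give dienylketene 15, which closes ring A by a disrotatory 6π electrocyclisation between the ketene carbon and the terminal CH2 (C8a–C4a) to dienone 16, and enolisation gives phenol 17. This is the Danheiser benzannulation of a cyclobutenone with a triisopropylsiloxyalkyne, the known route to resorcinol monosilyl ethers, and the 3-ethoxy group only supplies the third oxygen. No lasting stereocentre is created: the ring carbon of 14 that bears the ethoxyvinyl group is stereogenic only in passing, and the benzylic centre has no acidic or ionisable bond under neutral thermolysis and keeps its arrangement. The selectivity required is the orientation of the [2+2] step, and it is secured by the oxygen lone-pair polarisation of the siloxyalkyne, which makes the carbon carrying the stereocentre the nucleophile. The tert-butyl ester is chosen because its bulk and poor leaving group slow attack by the neighbouring new phenol, so the C8a hydroxyl stays free as the only unprotected oxygen of ring A.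

Step 7
Reactants: 17 tert-butyl (R)-3-[4-ethoxy-2-hydroxy-6-(triisopropylsilyloxy)phenyl]-3-phenylpropanoate
Product: 18 tert-butyl (R)-3-[4-ethoxy-3-formyl-2-hydroxy-6-(triisopropylsilyloxy)phenyl]-3-phenylpropanoate
Conditions: MgCl2 (3 equiv), Et3N (5 equiv), (CH2O)n (8 equiv), THF, reflux
Reagents that add atoms: paraformaldehyde (as formaldehyde), C=O
Why: In the magnesium-mediated ortho-formylation of phenols (Casnati–Skattebøl reaction) the magnesium phenoxide delivers coordinated formaldehyde through a cyclic transition state only to an ortho carbon, so with C8 blocked the reaction can occur only at C4a and not at the para carbon C6, and a second formaldehyde accepts hydride to give the aldehyde without any Lewis acid that would harm the ester or silyl ether.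

Step 8
Reactants: 18 tert-butyl (R)-3-[4-ethoxy-3-formyl-2-hydroxy-6-(triisopropylsilyloxy)phenyl]-3-phenylpropanoate; 19 1-ethynyl-4-methoxybenzene
Product: 21 tert-butyl (3R)-3-{4-ethoxy-2-hydroxy-3-[1-hydroxy-3-(4-methoxyphenyl)prop-2-yn-1-yl]-6-(triisopropylsilyloxy)phenyl}-3-phenylpropanoate (both carbinol epimers), via lithium arylacetylide 20 (not isolated)
Conditions: 19 (3 equiv), n-BuLi (2.9 equiv), THF, −78 °C; then 18, −78 → 0 °C; aq. NH4Cl; used crude
Reagents that add atoms: none
Why: This is a 1,2-addition of a lithium acetylide to a salicylaldehyde, with the first equivalent acting as base for the phenol; the tert-butyl ester is inert at this temperature, and the new carbinol centre forms unselectively, which does not matter because step 9 removes it.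

Step 9
Reactants: 21 tert-butyl (3R)-3-{4-ethoxy-2-hydroxy-3-[1-hydroxy-3-(4-methoxyphenyl)prop-2-yn-1-yl]-6-(triisopropylsilyloxy)phenyl}-3-phenylpropanoate
Product: 22 tert-butyl (R)-3-{4-ethoxy-2-hydroxy-3-[3-(4-methoxyphenyl)prop-2-ynoyl]-6-(triisopropylsilyloxy)phenyl}-3-phenylpropanoate
Conditions: MnO2 (activated, 20 equiv), CH2Cl2, rt
Reagents that add atoms: none
Why: MnO2 oxidation is selective for the doubly activated benzylic–propargylic alcohol under neutral conditions, and the resulting ynone is stabilised by its hydrogen bond to the ortho phenol.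

Step 10
Reactants: 22 tert-butyl (R)-3-{4-ethoxy-2-hydroxy-3-[3-(4-methoxyphenyl)prop-2-ynoyl]-6-(triisopropylsilyloxy)phenyl}-3-phenylpropanoate
Product: 24 tert-butyl (R)-3-[5-ethoxy-7-hydroxy-2-(4-methoxyphenyl)-4-oxo-4H-chromen-8-yl]-3-phenylpropanoate, via silyl flavone 23 (not isolated)
Conditions: 4-(dimethylamino)pyridine (20 mol %), DMF, 35 °C; then Bu4NF, AcOH, 0 °C → rt
Reagents that add atoms: none
Why: Nucleophile-catalysed 6-endo-dig oxa-Michael cyclisation of an o-alkynoylphenol closes ring C (the pyridine adds to the ynone β-carbon and the phenoxide replaces it by addition–elimination, which avoids the 5-exo path to the aurone), and buffered fluoride then cleaves the aryl silyl ether.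

Step 11
Reactants: 24 tert-butyl (R)-3-[5-ethoxy-7-hydroxy-2-(4-methoxyphenyl)-4-oxo-4H-chromen-8-yl]-3-phenylpropanoate
Product: 25 (R)-3-[5,7-dihydroxy-2-(4-hydroxyphenyl)-4-oxo-4H-chromen-8-yl]-3-phenylpropanoic acid
Conditions: BBr3 (10 equiv), CH2Cl2, −78 °C → rt; ice–water
Reagents that add atoms: none
Why: In this BBr3 ether and ester cleavage, chelation between C4=O and O5 removes the ethyl group first and the aryl methyl ether and tert-butyl ester follow, while the anhydrous, low-temperature medium avoids the hydrolytic pyranone opening behind a Wessely–Moser rearrangement and leaves the stereocentre, which bears no ionisable bond, unchanged.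

**Compound list**
1 | benzaldehyde | O=Cc1ccccc1 | starting material
2 | Meldrum's acid (2,2-dimethyl-1,3-dioxane-4,6-dione) | CC1(C)OC(=O)CC(=O)O1 | starting material
3 | 5-benzylidene-2,2-dimethyl-1,3-dioxane-4,6-dione | CC1(C)OC(=O)C(=Cc2ccccc2)C(=O)O1 | intermediate
4 | ethynyltrimethylsilane | C#C[Si](C)(C)C | starting material
5 | 2,2-dimethyl-5-[(1R)-1-phenyl-3-(trimethylsilyl)prop-2-yn-1-yl]-1,3-dioxane-4,6-dione | CC1(C)OC(=O)C(C(=O)O1)[C@H](c1ccccc1)C#C[Si](C)(C)C | intermediate
6 | (R)-3-phenyl-5-(trimethylsilyl)pent-4-ynoic acid (formed in the flask) | OC(=O)C[C@H](c1ccccc1)C#C[Si](C)(C)C | intermediate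
7 | (S)-3-phenylpent-4-ynoic acid | OC(=O)C[C@H](c1ccccc1)C#C | intermediate
8 | tert-butyl (S)-3-phenylpent-4-ynoate | CC(C)(C)OC(=O)C[C@H](c1ccccc1)C#C | intermediate
9 | C5-lithio derivative (lithium acetylide) of 8, arrangement at C3 unchanged (formed in the flask) | CC(C)(C)OC(=O)C[C@H](c1ccccc1)C#C[Li] | intermediate
10 | lithium (R)-5-tert-butoxy-5-oxo-3-phenylpent-1-yn-1-olate (lithium ynolate, formed in the flask) | CC(C)(C)OC(=O)C[C@H](c1ccccc1)C#C[O-].[Li+] | intermediate
11 | tert-butyl (R)-3-phenyl-5-(triisopropylsilyloxy)pent-4-ynoate | CC(C)(C)OC(=O)C[C@H](c1ccccc1)C#CO[Si](C(C)C)(C(C)C)C(C)C | intermediate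
12 | 3-ethoxycyclobut-2-en-1-one | CCOC1=CC(=O)C1 | starting material
13 | 3-ethoxybuta-1,3-dien-1-one (vinylketene, formed in the flask) | C=C(OCC)C=C=O | intermediate
14 | tert-butyl (3R)-3-[3-(1-ethoxyethenyl)-4-oxo-2-(triisopropylsilyloxy)cyclobut-1-en-1-yl]-3-phenylpropanoate, both ring epimers (formed in the flask) | CC(C)(C)OC(=O)C[C@H](c1ccccc1)C1=C(O[Si](C(C)C)(C(C)C)C(C)C)C(C(=C)OCC)C1=O | intermediate
15 | tert-butyl (3R,5E)-7-ethoxy-4-(oxomethylidene)-3-phenyl-5-(triisopropylsilyloxy)octa-5,7-dienoate (dienylketene, formed in the flask) | CC(C)(C)OC(=O)C[C@H](c1ccccc1)C(=C=O)/C(O[Si](C(C)C)(C(C)C)C(C)C)=C\C(=C)OCC | intermediate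
16 | tert-butyl (R)-3-[4-ethoxy-6-oxo-2-(triisopropylsilyloxy)cyclohexa-1,3-dien-1-yl]-3-phenylpropanoate (formed in the flask) | CC(C)(C)OC(=O)C[C@H](c1ccccc1)C1=C(O[Si](C(C)C)(C(C)C)C(C)C)C=C(OCC)CC1=O | intermediate
17 | tert-butyl (R)-3-[4-ethoxy-2-hydroxy-6-(triisopropylsilyloxy)phenyl]-3-phenylpropanoate | CC(C)(C)OC(=O)C[C@H](c1ccccc1)c1c(O[Si](C(C)C)(C(C)C)C(C)C)cc(OCC)cc1O | intermediate
18 | tert-butyl (R)-3-[4-ethoxy-3-formyl-2-hydroxy-6-(triisopropylsilyloxy)phenyl]-3-phenylpropanoate | CC(C)(C)OC(=O)C[C@H](c1ccccc1)c1c(O[Si](C(C)C)(C(C)C)C(C)C)cc(OCC)c(C=O)c1O | intermediate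
19 | 1-ethynyl-4-methoxybenzene (4-ethynylanisole) | C#Cc1ccc(OC)cc1 | starting material
20 | lithium (4-methoxyphenyl)acetylide (formed in the flask) | [Li]C#Cc1ccc(OC)cc1 | intermediate
21 | tert-butyl (3R)-3-{4-ethoxy-2-hydroxy-3-[1-hydroxy-3-(4-methoxyphenyl)prop-2-yn-1-yl]-6-(triisopropylsilyloxy)phenyl}-3-phenylpropanoate, both carbinol epimers | CC(C)(C)OC(=O)C[C@H](c1ccccc1)c1c(O[Si](C(C)C)(C(C)C)C(C)C)cc(OCC)c(C(O)C#Cc2ccc(OC)cc2)c1O | intermediate
22 | tert-butyl (R)-3-{4-ethoxy-2-hydroxy-3-[3-(4-methoxyphenyl)prop-2-ynoyl]-6-(triisopropylsilyloxy)phenyl}-3-phenylpropanoate | CC(C)(C)OC(=O)C[C@H](c1ccccc1)c1c(O[Si](C(C)C)(C(C)C)C(C)C)cc(OCC)c(C(=O)C#Cc2ccc(OC)cc2)c1O | intermediate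
23 | tert-butyl (R)-3-[5-ethoxy-2-(4-methoxyphenyl)-4-oxo-7-(triisopropylsilyloxy)-4H-chromen-8-yl]-3-phenylpropanoate (formed in the flask) | CC(C)(C)OC(=O)C[C@H](c1ccccc1)c1c(O[Si](C(C)C)(C(C)C)C(C)C)cc(OCC)c2c(=O)cc(-c3ccc(OC)cc3)oc12 | intermediate
24 | tert-butyl (R)-3-[5-ethoxy-7-hydroxy-2-(4-methoxyphenyl)-4-oxo-4H-chromen-8-yl]-3-phenylpropanoate | CC(C)(C)OC(=O)C[C@H](c1ccccc1)c1c(O)cc(OCC)c2c(=O)cc(-c3ccc(OC)cc3)oc12 | intermediate
25 | (R)-3-[5,7-dihydroxy-2-(4-hydroxyphenyl)-4-oxo-4H-chromen-8-yl]-3-phenylpropanoic acid | O=C(O)C[C@H](c1ccccc1)c1c(O)cc(O)c2c(=O)cc(-c3ccc(O)cc3)oc12 | target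

**Total step count:** 11. **Longest linear sequence:** 11 steps (1 → 25); compounds 2, 4, 12 and 19 are bought.

**Steps most likely to fail**

Step 5.
- What may go wrong: oxygen transfer needs time at −10 °C. During it, proton exchange between the acetylide (or the tert-butoxide being formed) and the ester α-CH2 may set in. That would lead to enolate oxidation or to retro-conjugate loss of the acetylide, with erosion of material and of enantiopurity.
- Fallback (from 8, back at 11): the polarity of the alkyne terminus is inverted. PhI(OH)OTs in CH2Cl2 over molecular sieves should convert 8 into [(R)-5-tert-butoxy-5-oxo-3-phenylpent-1-yn-1-yl](phenyl)iodonium tosylate F1. Catalytic CuOTf in MeCN should collapse this to tert-butyl (R)-3-phenyl-5-(tosyloxy)pent-4-ynoate F2. MeLi (2 equiv, THF, −78 °C) attacks sulfur and releases ynolate 10 within minutes at low temperature, and i-Pr3SiOTf then gives 11.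

Step 6.
- What may go wrong: the donor-stabilised cyclobutenone may open only at temperatures at which the siloxyalkyne rearranges, the vinylketene dimerises or acylates the product phenol, and the new phenol lactonises onto the ester.
- Fallback (from 11, back at 17): vinylketene 13 is generated at room temperature by a photochemical Wolff rearrangement, the second-generation form of the benzannulation. α-Lithiated ethyl vinyl ether (t-BuLi, THF) and N-methoxy-N-methylacetamide should give 3-ethoxybut-3-en-2-one F3. LiN(SiMe3)2 and CF3CO2CH2CF3 give 5-ethoxy-1,1,1-trifluorohex-5-ene-2,4-dione F4. MsN3, Et3N and water in MeCN convert this by detrifluoroacetylative diazo transfer into 1-diazo-3-ethoxybut-3-en-2-one F5. Irradiation of F5 with 11 (254 nm, ClCH2CH2Cl, rt), then brief warming to 80 °C, should run the same [2+2]/4π/6π sequence and form the same three bonds to give 17.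

Step 11.
- What may go wrong: the liberated acid may partly lactonise onto the 7-hydroxyl, the tert-butyl cation may be captured by an electron-rich ring, and prolonged acid exposure may open and reclose the pyranone.
- Fallback (from 24, back at 25): the groups are removed in stages, with the lactone used as internal protection. CF3CO2H in CH2Cl2 should remove only the tert-butyl group to give (R)-3-[5-ethoxy-7-hydroxy-2-(4-methoxyphenyl)-4-oxo-4H-chromen-8-yl]-3-phenylpropanoic acid F6. (CF3CO)2O then closes it deliberately to (10R)-5-ethoxy-2-(4-methoxyphenyl)-10-phenyl-9,10-dihydro-4H,8H-pyrano[2,3-f]chromene-4,8-dione F7. BBr3 (CH2Cl2, −78 → 0 °C) now has only two ethers to cleave and should give (10R)-5-hydroxy-2-(4-hydroxyphenyl)-10-phenyl-9,10-dihydro-4H,8H-pyrano[2,3-f]chromene-4,8-dione F8. LiOH (THF–H2O, 0 °C) followed by cold dilute HCl to pH 3 opens the activated aryl lactone to 25.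

**Further compounds**
F1 | step 5 | [(R)-5-tert-butoxy-5-oxo-3-phenylpent-1-yn-1-yl](phenyl)iodonium tosylate | CC(C)(C)OC(=O)C[C@H](c1ccccc1)C#C[I+]c1ccccc1.Cc1ccc(cc1)S(=O)(=O)[O-]
F2 | step 5 | tert-butyl (R)-3-phenyl-5-(tosyloxy)pent-4-ynoate | CC(C)(C)OC(=O)C[C@H](c1ccccc1)C#COS(=O)(=O)c1ccc(C)cc1
F3 | step 6 | 3-ethoxybut-3-en-2-one | C=C(OCC)C(C)=O
F4 | step 6 | 5-ethoxy-1,1,1-trifluorohex-5-ene-2,4-dione | C=C(OCC)C(=O)CC(=O)C(F)(F)F
F5 | step 6 | 1-diazo-3-ethoxybut-3-en-2-one | C=C(OCC)C(=O)C=[N+]=[N-]
F6 | step 11 | (R)-3-[5-ethoxy-7-hydroxy-2-(4-methoxyphenyl)-4-oxo-4H-chromen-8-yl]-3-phenylpropanoic acid | O=C(O)C[C@H](c1ccccc1)c1c(O)cc(OCC)c2c(=O)cc(-c3ccc(OC)cc3)oc12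
F7 | step 11 | (10R)-5-ethoxy-2-(4-methoxyphenyl)-10-phenyl-9,10-dihydro-4H,8H-pyrano[2,3-f]chromene-4,8-dione | O=C1C[C@H](c2ccccc2)c2c(O1)cc(OCC)c1c(=O)cc(-c3ccc(OC)cc3)oc21
F8 | step 11 | (10R)-5-hydroxy-2-(4-hydroxyphenyl)-10-phenyl-9,10-dihydro-4H,8H-pyrano[2,3-f]chromene-4,8-dione | O=C1C[C@H](c2ccccc2)c2c(O1)cc(O)c1c(=O)cc(-c3ccc(O)cc3)oc21
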